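## Retrosynthetic overview

1. The macrocycle is closed last at C7–C8 by a Pd-catalysed, hydroxyl-directed alkenyl C–H alkenylation of seco hydroxy enone 39 (terminal C8=C9 vinyl plus isopropenyl ketone).
2. C2=C3 (Z) comes from an Ando-type Horner–Wadsworth–Emmons union of phosphonate ester 27 (C1–C2 and C8–C24) with aldehyde 35 (C3–C7); the C1–O19 ester is made by carbodiimide coupling.
3. In 27, C10–C11 comes from Brown allylboration, C12=C13 (Z) from an Ando olefination, and the oxolane from anti-reduction of aldol adduct 12 followed by 5-exo epoxide opening.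
4. Aldol adduct 12 joins ethyl ketone 10 (C13–C18, via Sharpless kinetic resolution) and epoxy enal 4 (C19–C24, via Sharpless epoxidation of crotyl alcohol); aldehyde 35 comes from an Evans aldol with methacrolein.
5. Ring order: the two oxiranes first (C22–C23 kept, C13–C14 sacrificial), then the oxolane, then the 20-membered lactone.

Assumption: locants C1–C24 follow the lactone chain (C1 lactone carbonyl, C19 lactone carbinol, C24 epoxide methyl); the SMILES is read as (2Z,4S,6E,8Z,11R,12Z,14S,15S,17R,18R,19R,20E,22R,23R).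

## Route

Step 1
Reactants: 1 (2E)-but-2-en-1-ol
Product: 2 [(2R,3R)-3-methyloxiran-2-yl]methanol
Conditions: Ti(OiPr)4 (5 mol %), D-(−)-diisopropyl tartrate (6 mol %), t-BuOOH, 4 Å MS, CH2Cl2, −20 °C
Reagents that add atoms: tert-butyl hydroperoxide, CC(C)(C)OO
Why: Sharpless asymmetric epoxidation; the D-(−)-tartrate complex delivers oxygen to the alkene face that gives the (2R,3R)-epoxy alcohol, which sets C22 and C23.

Step 2
Reactants: 2 [(2R,3R)-3-methyloxiran-2-yl]methanol
Product: 3 (2S,3R)-3-methyloxirane-2-carbaldehyde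
Conditions: TEMPO (10 mol %), PhI(OAc)2, CH2Cl2, 0 °C to rt; dried solution used directly
Reagents that add atoms: none
Why: TEMPO/PhI(OAc)2 oxidation is neutral, so the epoxide and the α-stereocentre survive (the descriptor changes only through CIP priorities).

Step 3
Reactants: 3 (2S,3R)-3-methyloxirane-2-carbaldehyde
Product: 4 (2E)-3-[(2R,3R)-3-methyloxiran-2-yl]prop-2-enal
Conditions: Ph3P=CHCHO (1.1 equiv), CH2Cl2, rt
Reagents that add atoms: (triphenylphosphoranylidene)acetaldehyde, O=CC=P(c1ccccc1)(c1ccccc1)c1ccccc1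
Why: Wittig olefination with a stabilised ylide gives the (E)-enal (C20=C21) and adds C19–C20.

Step 4
Reactants: 5 N-methoxy-N-methylacetamide; 6 prop-2-enal
Product: 7 rac-3-hydroxy-N-methoxy-N-methylpent-4-enamide
Conditions: LiN(iPr)2, THF, −78 °C; then 6, −78 °C; AcOH quench
Reagents that add atoms: none
Why: Aldol addition of the amide lithium enolate occurs 1,2 at the aldehyde at low temperature and forms C15–C16; the racemate is resolved in step 5.

Step 5
Reactants: 7 rac-3-hydroxy-N-methoxy-N-methylpent-4-enamide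
Product: 8 (3S)-3-hydroxy-N-methoxy-N-methyl-3-[(2R)-oxiran-2-yl]propanamide
Conditions: Ti(OiPr)4 (0.2 equiv), L-(+)-diisopropyl tartrate (0.25 equiv), t-BuOOH (0.55 equiv), 4 Å MS, CH2Cl2, −20 °C
Reagents that add atoms: tert-butyl hydroperoxide, CC(C)(C)OO
Why: Sharpless kinetic resolution; with L-(+)-tartrate the (3S)-alcohol is epoxidised fast and anti-selectively (erythro) while the (3R)-alcohol is left and separated (yield at most 50 %), which sets C15 and the sacrificial C14 centre.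

Step 6
Reactants: 8 (3S)-3-hydroxy-N-methoxy-N-methyl-3-[(2R)-oxiran-2-yl]propanamide
Product: 9 (3S)-N,3-dimethoxy-N-methyl-3-[(2R)-oxiran-2-yl]propanamide
Conditions: MeI (excess), Ag2O, 4 Å MS, Et2O, rt, dark
Reagents that add atoms: iodomethane, CI
Why: Purdie methylation without strong base avoids Payne rearrangement and retro-aldol cleavage, so both stereocentres are kept.

Step 7
Reactants: 9 (3S)-N,3-dimethoxy-N-methyl-3-[(2R)-oxiran-2-yl]propanamide
Product: 10 (5S)-5-methoxy-5-[(2R)-oxiran-2-yl]pentan-3-one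
Conditions: EtMgBr (1.3 equiv), THF, −20 to 0 °C; aq NH4Cl
Reagents that add atoms: ethylmagnesium bromide, CC[Mg]Br
Why: Weinreb ketone synthesis; the chelated tetrahedral intermediate stops at the ketone and the amide reacts faster than the terminal epoxide at this temperature.

Step 8
Reactants: 10 (5S)-5-methoxy-5-[(2R)-oxiran-2-yl]pentan-3-one; 4 (2E)-3-[(2R,3R)-3-methyloxiran-2-yl]prop-2-enal
Product: 12 syn-aldol adduct (C13–C24 keto diepoxide), via Z-enol borinate 11 (not isolated)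
Conditions: (−)-Ipc2BOTf (Ipc groups from (+)-α-pinene), iPr2NEt, CH2Cl2, −78 °C; then 4, −78 to −20 °C; H2O2, MeOH, pH 7 buffer, 0 °C
Reagents that add atoms: none
Why: Paterson boron aldol; the bulky borane enolises the less hindered ethyl CH2 to the (Z)-enol borinate, which adds to the si face of the enal through a Zimmerman–Traxler chair under reagent control, giving the 18,19-syn adduct with 19R.

Step 9
Reactants: 12 syn-aldol adduct
Product: 14 oxolane diol (C13–C24), via anti-1,3-diol 13 (not isolated)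
Conditions: Me4NBH(OAc)3, MeCN/AcOH (3:1), −30 °C; aq KNaC4H4O6 work-up; crude 13, camphorsulfonic acid (5 mol %), CH2Cl2, 0 °C
Reagents that add atoms: none
Why: Evans–Saksena reduction delivers hydride from boron bound to the C19 hydroxyl and gives the 17,19-anti diol (17R); acid-catalysed 5-exo-tet opening of the terminal epoxide by the C17 hydroxyl then closes the oxolane with inversion at C14 (2,5-trans, C13 cis to OMe).

Step 10
Reactants: 14 oxolane diol
Product: 15 bis(triethylsilyl) ether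
Conditions: Et3SiCl (3 equiv), imidazole, DMF, 0 °C to rt
Reagents that add atoms: chlorotriethylsilane, CC[Si](Cl)(CC)CC
Why: Standard silylation of both hydroxyls; no stereocentre is touched.

Step 11
Reactants: 15 bis(triethylsilyl) ether
Product: 16 C13 aldehyde (19-O-TES)
Conditions: (COCl)2, DMSO, CH2Cl2, −78 °C; 15, −78 to −40 °C; Et3N, −78 to 0 °C
Reagents that add atoms: none
Why: Swern oxidation of silyl ethers cleaves and oxidises the primary triethylsilyl ether in one pot while the secondary one is inert; the cold, short base exposure limits epimerisation at C14.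

Step 12
Reactants: 17 prop-2-en-1-yl bromoacetate
Product: 18 prop-2-en-1-yl [bis(2-methylphenoxy)phosphoryl]acetate
Conditions: (2-MeC6H4O)2P(O)H, Et3N, CH2Cl2, 0 °C to rt
Reagents that add atoms: bis(2-methylphenyl) phosphonate, Cc1ccccc1O[PH](=O)Oc1ccccc1C
Why: Michaelis–Becker-type P-alkylation of the diaryl phosphite gives the Ando phosphonate.

Step 13
Reactants: 18 prop-2-en-1-yl [bis(2-methylphenoxy)phosphoryl]acetate
Product: 19 prop-2-en-1-yl 2-[bis(2-methylphenoxy)phosphoryl]propanoate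
Conditions: NaH, MeI, THF/DMSO, 0 °C to rt
Reagents that add atoms: iodomethane, CI
Why: C-methylation of the stabilised phosphonate anion installs the future C2 and C12 methyl groups (racemic, which is irrelevant).

Step 14
Reactants: 16 C13 aldehyde; 19 prop-2-en-1-yl 2-[bis(2-methylphenoxy)phosphoryl]propanoate
Product: 20 allyl (12Z)-enoate (C11–C24)
Conditions: 19 (1.3 equiv), NaH, THF, 0 °C; then 16, −78 to −20 °C
Reagents that add atoms: none
Why: Ando variant of the Horner–Wadsworth–Emmons reaction; the electron-poor diaryl phosphonate collapses fast from the kinetic adduct and gives the (12Z)-trisubstituted enoate with C14 cis to the ester carbon.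

Step 15
Reactants: 20 allyl (12Z)-enoate
Product: 21 (12Z)-allylic alcohol
Conditions: iBu2AlH (2.5 equiv), CH2Cl2, −78 °C; aq KNaC4H4O6
Reagents that add atoms: none
Why: Hydride reduction of the ester at −78 °C leaves the vinyl epoxide, the silyl ether and the alkene geometry intact.

Step 16
Reactants: 21 (12Z)-allylic alcohol
Product: 22 (12Z)-enal
Conditions: MnO2 (20 equiv), CH2Cl2, rt; used at once
Reagents that add atoms: none
Why: Neutral allylic oxidation with MnO2 keeps the (Z)-geometry of the 2-methyl enal.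

Step 17
Reactants: 22 (12Z)-enal
Product: 23 C8–C24 homoallylic alcohol (11R)
Conditions: (lIpc)2B(allyl) (B-allyldiisopinocampheylborane with Ipc groups from (−)-α-pinene, salt-free), Et2O, −78 °C; then NaBO3·4H2O, THF/H2O, rt
Reagents that add atoms: B-allyldiisopinocampheylborane, C=CCB([C@H]1C[C@H]2C[C@@H]([C@@H]1C)C2(C)C)[C@H]1C[C@H]2C[C@@H]([C@@H]1C)C2(C)C
Why: Brown allylboration; the chair transition state of this reagent antipode attacks the re face of the aldehyde, forming C10–C11 and setting 11R under reagent control.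

Step 18
Reactants: 23 C8–C24 homoallylic alcohol
Product: 24 11-O-TBS ether
Conditions: t-BuMe2SiOTf, 2,6-lutidine, CH2Cl2, −78 °C
Reagents that add atoms: tert-butyldimethylsilyl trifluoromethanesulfonate, CC(C)(C)[Si](C)(C)OS(=O)(=O)C(F)(F)F
Why: Silylation of the hindered allylic alcohol with the silyl triflate is fast at −78 °C, where the buffered medium spares the vinyl epoxide.

Step 19
Reactants: 24 11-O-TBS ether
Product: 25 C19 alcohol
Conditions: HF·pyridine, pyridine, THF, 0 °C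
Reagents that add atoms: none
Why: Buffered fluoride cleaves the triethylsilyl ether much faster than the tert-butyldimethylsilyl ether (selective desilylation).

Step 20
Reactants: 19 prop-2-en-1-yl 2-[bis(2-methylphenoxy)phosphoryl]propanoate
Product: 26 2-[bis(2-methylphenoxy)phosphoryl]propanoic acid
Conditions: Pd(PPh3)4 (5 mol %), morpholine, THF, rt; acidic work-up
Reagents that add atoms: none
Why: Tsuji–Trost deallylation removes the allyl ester under neutral conditions without touching the aryl phosphonate esters.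

Step 21
Reactants: 25 C19 alcohol; 26 2-[bis(2-methylphenoxy)phosphoryl]propanoic acid
Product: 27 phosphonate ester (C1–C2 plus C8–C24)
Conditions: DCC, DMAP (10 mol %), CH2Cl2, 0 °C to rt
Reagents that add atoms: none
Why: Steglich esterification forms the C1–O19 lactone ester bond with a saturated acid, so no enoate isomerisation can occur; C19 is not touched.

Step 22
Reactants: 28 propanoyl chloride
Product: 29 (4R)-4-benzyl-3-propanoyl-1,3-oxazolidin-2-one
Conditions: (4R)-4-benzyl-1,3-oxazolidin-2-one, n-BuLi, THF, −78 °C; then 28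
Reagents that add atoms: (4R)-4-benzyl-1,3-oxazolidin-2-one, O=C1N[C@H](Cc2ccccc2)CO1
Why: N-acylation of the lithiated auxiliary gives the Evans propionimide.

Step 23
Reactants: 29 (4R)-4-benzyl-3-propanoyl-1,3-oxazolidin-2-one; 30 2-methylprop-2-enal
Product: 32 Evans syn-aldol adduct, via dibutylboron Z-enolate 31 (not isolated)
Conditions: Bu2BOTf, Et3N, CH2Cl2, 0 °C; then 30, −78 to 0 °C; H2O2, MeOH, pH 7 buffer
Reagents that add atoms: none
Why: Evans syn aldol; the (Z)-boron enolate reacts through a dipole-minimised Zimmerman–Traxler chair, and the (4R)-auxiliary sets the (2R,3R) adduct, which carries C4 in the target configuration (4S after chain extension).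

Step 24
Reactants: 32 Evans syn-aldol adduct
Product: 33 triethylsilyl ether of 32
Conditions: Et3SiOTf, 2,6-lutidine, CH2Cl2, −78 to 0 °C
Reagents that add atoms: triethylsilyl trifluoromethanesulfonate, CC[Si](CC)(CC)OS(=O)(=O)C(F)(F)F
Why: Silyl protection of the C5 carbinol; no stereocentre is touched.

Step 25
Reactants: 33 triethylsilyl ether of 32
Product: 34 (2S,3R)-2,4-dimethyl-3-[(triethylsilyl)oxy]pent-4-en-1-ol
Conditions: LiBH4, MeOH (1.1 equiv), THF, 0 °C
Reagents that add atoms: none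
Why: Reductive cleavage of the imide gives the primary alcohol and frees the auxiliary without epimerising C4.

Step 26
Reactants: 34 (2S,3R)-2,4-dimethyl-3-[(triethylsilyl)oxy]pent-4-en-1-ol
Product: 35 (2R,3R)-2,4-dimethyl-3-[(triethylsilyl)oxy]pent-4-enal
Conditions: Dess–Martin periodinane, NaHCO3, CH2Cl2, 0 °C to rt; used at once
Reagents that add atoms: none
Why: Buffered Dess–Martin oxidation gives the α-chiral aldehyde without epimerisation.

Step 27
Reactants: 27 phosphonate ester; 35 (2R,3R)-2,4-dimethyl-3-[(triethylsilyl)oxy]pent-4-enal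
Product: 36 (2Z)-enoate seco compound (5-O-TES, 11-O-TBS)
Conditions: 27, NaH (0.95 equiv), THF, 0 °C; then 35 (1.2 equiv), −78 to −30 °C
Reagents that add atoms: none
Why: Ando-type Z-selective Horner–Wadsworth–Emmons fragment union forms C2=C3 (2Z); the preformed phosphonate anion is weakly basic, so C4 is not epimerised.

Step 28
Reactants: 36 (2Z)-enoate seco compound
Product: 37 C5 alcohol (11-O-TBS)
Conditions: HF·pyridine, pyridine, THF, 0 °C
Reagents that add atoms: none
Why: Selective cleavage of the triethylsilyl ether in the presence of the tert-butyldimethylsilyl ether.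

Step 29
Reactants: 37 C5 alcohol
Product: 38 isopropenyl ketone (11-O-TBS)
Conditions: Dess–Martin periodinane, NaHCO3, CH2Cl2, 0 °C
Reagents that add atoms: none
Why: Buffered Dess–Martin oxidation forms the C5 ketone late and under near-neutral conditions, so the doubly activated C4–H is not epimerised.

Step 30
Reactants: 38 isopropenyl ketone
Product: 39 seco hydroxy enone (free 11R-OH)
Conditions: HF·pyridine (excess), pyridine, THF, 0 °C to rt
Reagents that add atoms: none
Why: Buffered acidic fluoride removes the allylic silyl ether without a basic medium that would epimerise C4.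

Step 31
Reactants: 39 seco hydroxy enone
Product: 40 CNP0117824.2 (target)
Conditions: Pd(OAc)2 (20 mol %), N-acetylglycine (40 mol %), 1,4-benzoquinone (2 equiv), 4 Å MS, PhMe/t-AmOH (4:1), 45 °C, syringe-pump addition of 39 to 1 mM
Reagents that add atoms: none
Why: Proposed new method: a macrocyclising, hydroxyl-directed alkenyl C–H alkenylation (dehydrogenative Heck reaction) in which the C11 hydroxyl binds divalent palladium, carboxylate-assisted metalation–deprotonation cleaves the C8–H that is cis to C10 through a six-membered oxa-palladacycle (fixing 8Z), the tethered isopropenyl ketone (the only unhindered electron-poor alkene) inserts to form C7–C8 with Pd at C6, syn β-hydride elimination towards C7 gives the conjugated 6E alkene and benzoquinone reoxidises zerovalent palladium; the closest known reactions are intermolecular chelation-assisted (hydroxyl- or amide-directed) Z-selective alkenyl C–H olefinations with acrylates and macrocyclising Heck reactions of vinyl iodides with enones, whereas a ring-closing version on an α-branched enone has not been shown.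

## Compound list

1 | (2E)-but-2-en-1-ol | C/C=C/CO | starting material
2 | [(2R,3R)-3-methyloxiran-2-yl]methanol | OC[C@H]1O[C@@H]1C | intermediate
3 | (2S,3R)-3-methyloxirane-2-carbaldehyde | O=C[C@H]1O[C@@H]1C | intermediate
4 | (2E)-3-[(2R,3R)-3-methyloxiran-2-yl]prop-2-enal (C19–C24) | O=C/C=C/[C@H]1O[C@@H]1C | intermediate
5 | N-methoxy-N-methylacetamide | CC(=O)N(C)OC | starting material
6 | prop-2-enal | C=CC=O | starting material
7 | rac-3-hydroxy-N-methoxy-N-methylpent-4-enamide | C=CC(O)CC(=O)N(C)OC | intermediate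
8 | (3S)-3-hydroxy-N-methoxy-N-methyl-3-[(2R)-oxiran-2-yl]propanamide | CON(C)C(=O)C[C@H](O)[C@H]1CO1 | intermediate
9 | (3S)-N,3-dimethoxy-N-methyl-3-[(2R)-oxiran-2-yl]propanamide | CON(C)C(=O)C[C@H](OC)[C@H]1CO1 | intermediate
10 | (5S)-5-methoxy-5-[(2R)-oxiran-2-yl]pentan-3-one (C13–C18) | CCC(=O)C[C@H](OC)[C@H]1CO1 | intermediate
11 | (Z)-enol diisopinocampheylborinate of 10 (enolised at C18; not isolated) | C/C=C(\OB([C@@H]1C[C@@H]2C[C@H]([C@H]1C)C2(C)C)[C@@H]1C[C@@H]2C[C@H]([C@H]1C)C2(C)C)C[C@H](OC)[C@H]1CO1 | intermediate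
12 | (1S,4S,5R,6E)-5-hydroxy-1-methoxy-4-methyl-7-[(2R,3R)-3-methyloxiran-2-yl]-1-[(2R)-oxiran-2-yl]hept-6-en-3-one (18,19-syn) | C[C@H]1O[C@@H]1/C=C/[C@@H](O)[C@H](C)C(=O)C[C@H](OC)[C@H]1CO1 | intermediate
13 | (1S,3R,4R,5R,6E)-1-methoxy-4-methyl-7-[(2R,3R)-3-methyloxiran-2-yl]-1-[(2R)-oxiran-2-yl]hept-6-ene-3,5-diol (17,19-anti; not isolated) | C[C@H]1O[C@@H]1/C=C/[C@@H](O)[C@H](C)[C@H](O)C[C@H](OC)[C@H]1CO1 | intermediate
14 | (2S,3R,4E)-2-[(2R,4S,5S)-5-(hydroxymethyl)-4-methoxyoxolan-2-yl]-5-[(2R,3R)-3-methyloxiran-2-yl]pent-4-en-3-ol | C[C@H]1O[C@@H]1/C=C/[C@@H](O)[C@H](C)[C@H]1C[C@H](OC)[C@H](CO)O1 | intermediate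
15 | 14 with both hydroxyls (O13 and O19) as triethylsilyl ethers | C[C@H]1O[C@@H]1/C=C/[C@@H](O[Si](CC)(CC)CC)[C@H](C)[C@H]1C[C@H](OC)[C@H](CO[Si](CC)(CC)CC)O1 | intermediate
16 | (2R,3S,5R)-3-methoxy-5-{(2R,3R,4E)-5-[(2R,3R)-3-methyloxiran-2-yl]-3-[(triethylsilyl)oxy]pent-4-en-2-yl}oxolane-2-carbaldehyde | C[C@H]1O[C@@H]1/C=C/[C@@H](O[Si](CC)(CC)CC)[C@H](C)[C@H]1C[C@H](OC)[C@H](C=O)O1 | intermediate
17 | prop-2-en-1-yl bromoacetate | C=CCOC(=O)CBr | starting material
18 | prop-2-en-1-yl [bis(2-methylphenoxy)phosphoryl]acetate | C=CCOC(=O)CP(=O)(Oc1ccccc1C)Oc1ccccc1C | intermediate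
19 | prop-2-en-1-yl 2-[bis(2-methylphenoxy)phosphoryl]propanoate (racemic) | C=CCOC(=O)C(C)P(=O)(Oc1ccccc1C)Oc1ccccc1C | intermediate
20 | prop-2-en-1-yl (2Z)-3-[(2S,3S,5R)-3-methoxy-5-{(2R,3R,4E)-5-[(2R,3R)-3-methyloxiran-2-yl]-3-[(triethylsilyl)oxy]pent-4-en-2-yl}oxolan-2-yl]-2-methylprop-2-enoate | C=CCOC(=O)/C(C)=C\[C@@H]1O[C@H](C[C@@H]1OC)[C@@H](C)[C@H](O[Si](CC)(CC)CC)/C=C/[C@H]2O[C@@H]2C | intermediate
21 | (2Z)-2-methylprop-2-en-1-ol corresponding to 20 (C11 primary alcohol, 12Z) | OC/C(C)=C\[C@@H]1O[C@H](C[C@@H]1OC)[C@@H](C)[C@H](O[Si](CC)(CC)CC)/C=C/[C@H]2O[C@@H]2C | intermediate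
22 | (2Z)-2-methylprop-2-enal corresponding to 21 (C11 aldehyde, 12Z) | O=C/C(C)=C\[C@@H]1O[C@H](C[C@@H]1OC)[C@@H](C)[C@H](O[Si](CC)(CC)CC)/C=C/[C@H]2O[C@@H]2C | intermediate
23 | (1Z,3R)-1-[(2S,3S,5R)-3-methoxy-5-{(2R,3R,4E)-5-[(2R,3R)-3-methyloxiran-2-yl]-3-[(triethylsilyl)oxy]pent-4-en-2-yl}oxolan-2-yl]-2-methylhexa-1,5-dien-3-ol (C8–C24, 11R) | C=CC[C@@H](O)/C(C)=C\[C@@H]1O[C@H](C[C@@H]1OC)[C@@H](C)[C@H](O[Si](CC)(CC)CC)/C=C/[C@H]2O[C@@H]2C | intermediate
24 | 23 with O11 as tert-butyldimethylsilyl ether | C=CC[C@@H](O[Si](C)(C)C(C)(C)C)/C(C)=C\[C@@H]1O[C@H](C[C@@H]1OC)[C@@H](C)[C@H](O[Si](CC)(CC)CC)/C=C/[C@H]2O[C@@H]2C | intermediate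
25 | 24 with the O19 triethylsilyl group removed (free 19R hydroxyl) | C=CC[C@@H](O[Si](C)(C)C(C)(C)C)/C(C)=C\[C@@H]1O[C@H](C[C@@H]1OC)[C@@H](C)[C@H](O)/C=C/[C@H]2O[C@@H]2C | intermediate
26 | 2-[bis(2-methylphenoxy)phosphoryl]propanoic acid (racemic) | CC(C(=O)O)P(=O)(Oc1ccccc1C)Oc1ccccc1C | intermediate
27 | O19 ester of 25 with acid 26 (both epimers at the phosphonate carbon) | C=CC[C@@H](O[Si](C)(C)C(C)(C)C)/C(C)=C\[C@@H]1O[C@H](C[C@@H]1OC)[C@@H](C)[C@H](OC(=O)C(C)P(=O)(Oc1ccccc1C)Oc1ccccc1C)/C=C/[C@H]2O[C@@H]2C | intermediate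
28 | propanoyl chloride | CCC(Cl)=O | starting material
29 | (4R)-4-benzyl-3-propanoyl-1,3-oxazolidin-2-one | CCC(=O)N1[C@H](Cc2ccccc2)COC1=O | intermediate
30 | 2-methylprop-2-enal | CC(=C)C=O | starting material
31 | dibutylboron (Z)-enolate of 29 (not isolated) | C/C=C(\OB(CCCC)CCCC)N1[C@H](Cc2ccccc2)COC1=O | intermediate
32 | (4R)-4-benzyl-3-[(2R,3R)-3-hydroxy-2,4-dimethylpent-4-enoyl]-1,3-oxazolidin-2-one | C=C(C)[C@H](O)[C@@H](C)C(=O)N1[C@H](Cc2ccccc2)COC1=O | intermediate
33 | (4R)-4-benzyl-3-{(2R,3R)-2,4-dimethyl-3-[(triethylsilyl)oxy]pent-4-enoyl}-1,3-oxazolidin-2-one | C=C(C)[C@H](O[Si](CC)(CC)CC)[C@@H](C)C(=O)N1[C@H](Cc2ccccc2)COC1=O | intermediate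
34 | (2S,3R)-2,4-dimethyl-3-[(triethylsilyl)oxy]pent-4-en-1-ol | C=C(C)[C@H](O[Si](CC)(CC)CC)[C@@H](C)CO | intermediate
35 | (2R,3R)-2,4-dimethyl-3-[(triethylsilyl)oxy]pent-4-enal (C3–C7) | C=C(C)[C@H](O[Si](CC)(CC)CC)[C@@H](C)C=O | intermediate
36 | O19 ester of 25 with (2Z,4S,5R)-2,4,6-trimethyl-5-[(triethylsilyl)oxy]hepta-2,6-dienoic acid (seco compound, 5-O-TES, 11-O-TBS) | C=CC[C@@H](O[Si](C)(C)C(C)(C)C)/C(C)=C\[C@@H]1O[C@H](C[C@@H]1OC)[C@@H](C)[C@H](OC(=O)/C(C)=C\[C@H](C)[C@@H](O[Si](CC)(CC)CC)C(C)=C)/C=C/[C@H]2O[C@@H]2C | intermediate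
37 | 36 with the O5 triethylsilyl group removed (5R alcohol) | C=CC[C@@H](O[Si](C)(C)C(C)(C)C)/C(C)=C\[C@@H]1O[C@H](C[C@@H]1OC)[C@@H](C)[C@H](OC(=O)/C(C)=C\[C@H](C)[C@@H](O)C(C)=C)/C=C/[C@H]2O[C@@H]2C | intermediate
38 | O19 ester of 25 with (2Z,4S)-2,4,6-trimethyl-5-oxohepta-2,6-dienoic acid (C5 ketone, 11-O-TBS) | C=CC[C@@H](O[Si](C)(C)C(C)(C)C)/C(C)=C\[C@@H]1O[C@H](C[C@@H]1OC)[C@@H](C)[C@H](OC(=O)/C(C)=C\[C@H](C)C(=O)C(C)=C)/C=C/[C@H]2O[C@@H]2C | intermediate
39 | 38 with the O11 silyl group removed (free 11R hydroxyl; terminal C8=C9 and C6=C7 alkenes) | C=CC[C@@H](O)/C(C)=C\[C@@H]1O[C@H](C[C@@H]1OC)[C@@H](C)[C@H](OC(=O)/C(C)=C\[C@H](C)C(=O)C(C)=C)/C=C/[C@H]2O[C@@H]2C | intermediate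
40 | CNP0117824.2, (2Z,4S,6E,8Z,11R,12Z,14S,15S,17R,18R,19R,20E,22R,23R)-macrolide | CO[C@H]1C[C@H]2O[C@H]1/C=C(/C)[C@H](O)C/C=C\C=C(/C)C(=O)[C@@H](C)/C=C(/C)C(=O)O[C@H](/C=C/[C@H]1O[C@@H]1C)[C@@H]2C | target

## Step count and risks

Total step count: 31.
Longest linear sequence: 20 steps (steps 4–7, 8–11, 14–19, 21, 27–31, from 5 and 6 to 40).

The three steps most likely to fail:

Step 31 (the proposed new step). The C8–H cleavage may be too slow against oxidation of the C11 carbinol by divalent palladium. Transient zerovalent palladium may ionise the vinyl epoxide or the C19 allylic ester. β-Hydride elimination may give the exocyclic methylene isomer. The fallback uses known chemistry and replaces the C–H cleavage by oxidative addition into a preformed (8Z)-C–I bond, a macrocyclising Mizoroki–Heck reaction of the kind used for dienone lactones; it still relies on the same insertion and β-hydride elimination at the enone. It sets out from 24 and comes back at 40. The terminal alkene of 24 is cleaved (OsO4 cat., NaIO4, 2,6-lutidine, dioxane/H2O) to the C9 aldehyde F1. Stork–Zhao olefination ([Ph3PCH2I]I, NaN(SiMe3)2, THF/DMPU, −78 °C) gives the (8Z)-vinyl iodide F2. Steps 19, 21, 27, 28 and 29 are then repeated on this series to give the C19 alcohol F3, the phosphonate ester F4, the (2Z)-enoate F5 (from F4 and 35), the C5 alcohol F6 and the iodo enone F7. Ring closure with Pd(OAc)2, Bu4NCl and NaHCO3 in DMF at 25 °C and 1 mM gives the 11-O-TBS macrocycle F8, and HF·pyridine/pyridine gives 40.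

Step 9. The vinyl epoxide has to survive AcOH and camphorsulfonic acid while the terminal epoxide is opened. The fallback carries a diene through the acid steps and epoxidises afterwards. It sets out from 10 and comes back at 15. Enol borinate 11 is added to commercial (2E,4E)-hexa-2,4-dienal F9 under the conditions of step 8 to give the dienyl aldol adduct F10. Me4NBH(OAc)3 and then camphorsulfonic acid give the oxolane diol F12 through the anti-diol F11 (not isolated), and Et3SiCl/imidazole gives the bis(triethylsilyl) ether F13. Shi epoxidation (D-fructose-derived ketone, 2KHSO5·KHSO4·K2SO4, K2CO3, MeCN/dimethoxymethane/H2O, 0 °C) then epoxidises the distal C22=C23 bond, which is more electron-rich than the one next to the silyloxy carbon, from the face that gives the (22R,23R)-epoxide 15.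

Step 8. Enolisation of 10 may occur in part at C16 (with loss of methoxide), and the boron triflate may attack the epoxides. The fallback generates the C18 enolate regiospecifically by conjugate reduction. It sets out from 9 and comes back at 12. Vinylmagnesium bromide (THF, −40 °C) converts 9 into the vinyl ketone F14. Hydrogen-mediated reductive aldol coupling with 4 (Rh(cod)2OTf, chiral TADDOL-type phosphonite, Li2CO3, H2 1 atm, CH2Cl2) forms the (Z)-rhodium enolate only at C18 and gives the syn adduct 12.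

## Further compounds

F1 | step 31 | C9 aldehyde from 24 (C8 removed; 11-O-TBS, 19-O-TES) | O=CC[C@@H](O[Si](C)(C)C(C)(C)C)/C(C)=C\[C@@H]1O[C@H](C[C@@H]1OC)[C@@H](C)[C@H](O[Si](CC)(CC)CC)/C=C/[C@H]2O[C@@H]2C
F2 | step 31 | (8Z)-vinyl iodide (C8–C24; 11-O-TBS, 19-O-TES) | I/C=C\C[C@@H](O[Si](C)(C)C(C)(C)C)/C(C)=C\[C@@H]1O[C@H](C[C@@H]1OC)[C@@H](C)[C@H](O[Si](CC)(CC)CC)/C=C/[C@H]2O[C@@H]2C
F3 | step 31 | F2 with free 19R hydroxyl | I/C=C\C[C@@H](O[Si](C)(C)C(C)(C)C)/C(C)=C\[C@@H]1O[C@H](C[C@@H]1OC)[C@@H](C)[C@H](O)/C=C/[C@H]2O[C@@H]2C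
F4 | step 31 | O19 ester of F3 with acid 26 | I/C=C\C[C@@H](O[Si](C)(C)C(C)(C)C)/C(C)=C\[C@@H]1O[C@H](C[C@@H]1OC)[C@@H](C)[C@H](OC(=O)C(C)P(=O)(Oc1ccccc1C)Oc1ccccc1C)/C=C/[C@H]2O[C@@H]2C
F5 | step 31 | (2Z)-enoate from F4 and 35 (5-O-TES, 11-O-TBS, 8Z-iodide) | I/C=C\C[C@@H](O[Si](C)(C)C(C)(C)C)/C(C)=C\[C@@H]1O[C@H](C[C@@H]1OC)[C@@H](C)[C@H](OC(=O)/C(C)=C\[C@H](C)[C@@H](O[Si](CC)(CC)CC)C(C)=C)/C=C/[C@H]2O[C@@H]2C
F6 | step 31 | F5 with free 5R hydroxyl | I/C=C\C[C@@H](O[Si](C)(C)C(C)(C)C)/C(C)=C\[C@@H]1O[C@H](C[C@@H]1OC)[C@@H](C)[C@H](OC(=O)/C(C)=C\[C@H](C)[C@@H](O)C(C)=C)/C=C/[C@H]2O[C@@H]2C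
F7 | step 31 | iodo enone (C5 ketone, 11-O-TBS, 8Z-iodide) | I/C=C\C[C@@H](O[Si](C)(C)C(C)(C)C)/C(C)=C\[C@@H]1O[C@H](C[C@@H]1OC)[C@@H](C)[C@H](OC(=O)/C(C)=C\[C@H](C)C(=O)C(C)=C)/C=C/[C@H]2O[C@@H]2C
F8 | step 31 | 11-O-tert-butyldimethylsilyl ether of 40 | CO[C@H]1C[C@H]2O[C@H]1/C=C(/C)[C@H](O[Si](C)(C)C(C)(C)C)C/C=C\C=C(/C)C(=O)[C@@H](C)/C=C(/C)C(=O)O[C@H](/C=C/[C@H]1O[C@@H]1C)[C@@H]2C
F9 | step 9 | (2E,4E)-hexa-2,4-dienal | C/C=C/C=C/C=O
F10 | step 9 | (1S,4S,5R,6E,8E)-5-hydroxy-1-methoxy-4-methyl-1-[(2R)-oxiran-2-yl]deca-6,8-dien-3-one | C/C=C/C=C/[C@@H](O)[C@H](C)C(=O)C[C@H](OC)[C@H]1CO1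
F11 | step 9 | (1S,3R,4R,5R,6E,8E)-1-methoxy-4-methyl-1-[(2R)-oxiran-2-yl]deca-6,8-diene-3,5-diol (not isolated) | C/C=C/C=C/[C@@H](O)[C@H](C)[C@H](O)C[C@H](OC)[C@H]1CO1
F12 | step 9 | (2S,3R,4E,6E)-2-[(2R,4S,5S)-5-(hydroxymethyl)-4-methoxyoxolan-2-yl]octa-4,6-dien-3-ol | C/C=C/C=C/[C@@H](O)[C@H](C)[C@H]1C[C@H](OC)[C@H](CO)O1
F13 | step 9 | bis(triethylsilyl) ether of F12 | C/C=C/C=C/[C@@H](O[Si](CC)(CC)CC)[C@H](C)[C@H]1C[C@H](OC)[C@H](CO[Si](CC)(CC)CC)O1
F14 | step 8 | (5S)-5-methoxy-5-[(2R)-oxiran-2-yl]pent-1-en-3-one | C=CC(=O)C[C@H](OC)[C@H]1CO1
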